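The cinnamate is removed and O6 is returned to the ketone level. This exposes a β-hydroxy ketone (eudesmane numbering): the C4 hydroxyl of ring A and the C6 carbonyl of ring B are 1,3-related across the ring-fusion carbon C5. Everything rests on cutting C4–C5 as an aldol bond. In the forward direction, one reversible, base-mediated ketone–ketone aldol addition forms that bond and closes ring A. It also lets C4, C5 and C7 settle thermodynamically around the fixed quaternary C10. The precursor is a monocyclic menthone-type ring B ketone whose C10 carries the angular methyl and a 4-oxopentyl arm. C10 comes from a catalytic asymmetric conjugate addition to piperitone.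

Key step: step 3

**Numbering and target.** Ring A is C1–C5 plus C10, and ring B is C5–C10. C14 sits on C10, C15 on C4, and the isopropyl group on C7. The target SMILES reads as 4β-OH (axial), 5α-H, 6β-acyloxy (axial), 7β-isopropyl (equatorial), 10β-methyl and an E alkene. This is (4S,5S,6R,7S,10R).

**Assumption.** The sense of induction of the carbene ligand on piperitone is not predicted here. The ligand is written as its S antipode, and the antipode meant is the one that puts the arm on the α face of C10, anti to the isopropyl group.

**Design choices.**
- (a) Copper catalysts with ferrocenyl diphosphines are established for β-unsubstituted cyclic and for acyclic acceptors, not for quaternary carbons on 3-methylcyclohexenones. The copper–NHC/Grignard system developed for that substrate class is used instead.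
- (b) That system needs an alkylmagnesium bromide in Et2O, so the arm is introduced as a pent-4-enyl group. The methyl ketone is unmasked by a near-neutral oxidation, not by acid, which could start a premature condensation.
- (c) C7 stays α to the C6 ketone until step 4 and is re-equilibrated in step 3. The optical purity of the piperitone therefore does not limit that of the product, as long as the catalyst controls the face at C10.

Step 1
Reactants: 1 (S)-piperitone; 2 5-bromopent-1-ene
Product: 5 (2S,5R)-5-methyl-5-(pent-4-en-1-yl)-2-(propan-2-yl)cyclohexan-1-one, via pent-4-enylmagnesium bromide 3 (not isolated), via bromomagnesium C5-enolate 4 (not isolated)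
Conditions: 2, Mg, Et2O, reflux; solution of 3 added slowly to 1, Cu(OTf)2 (3 mol %), (S)-3-(1-hydroxy-3,3-dimethylbutan-2-yl)-1-mesityl-4,5-dihydroimidazolium hexafluorophosphate (4 mol %), Et2O, −30 °C; 1 M aq HCl
Reagents that add atoms: none
Why: Copper–NHC-catalysed asymmetric conjugate addition of an alkyl Grignard reagent to a 3-methylcyclohex-2-enone is an established route to all-carbon quaternary centres, and here the chiral carbene should select the enone face anti to the isopropyl group so that C10 forms as R, while the remote, conformationally mobile C7 centre exerts little bias and the 6-isopropyl group disfavours 1,2-addition.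

Step 2
Reactants: 5 (2S,5R)-5-methyl-5-(pent-4-en-1-yl)-2-(propan-2-yl)cyclohexan-1-one
Product: 6 (2S,5R)-5-methyl-5-(4-oxopentyl)-2-(propan-2-yl)cyclohexan-1-one
Conditions: PdCl2 (10 mol %), CuCl (1 equiv), O2 (1 atm), DMF/H2O (7:1), rt
Reagents that add atoms: water, O
Why: In this Tsuji–Wacker oxidation, Markovnikov hydroxypalladation of the monosubstituted alkene followed by β-hydride elimination should give the methyl ketone under near-neutral conditions that leave the ring ketone and C10 untouched and create no stereocentre.

Step 3
Reactants: 6 (2S,5R)-5-methyl-5-(4-oxopentyl)-2-(propan-2-yl)cyclohexan-1-one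
Product: 7 4β-hydroxy-5αH-eudesman-6-one, (2S,4aR,8S,8aR)-8-hydroxy-4a,8-dimethyl-2-(propan-2-yl)octahydronaphthalen-1(2H)-one
Conditions: KOH (0.2 equiv), MeOH/H2O (9:1), 0 °C → rt; AcOH quench at 0 °C
Reagents that add atoms: none
Why: Catalytic hydroxide enolises the ring B ketone reversibly towards C5, and this enolate adds to the C4 carbonyl at the end of the arm on C10, which forms C4–C5; the closest known reaction type is the base-mediated intramolecular aldol addition of 1,7-diketones that stops at the cyclic β-hydroxy ketone. Ring A closes in the 6-(enolexo)-exo-trig mode, with the enolate C5=C6 bond outside the forming six-membered ring and the C4=O bond exocyclic to it. Since aldol addition, retro-aldol cleavage and enolisation at C5 and C7 should all be faster at room temperature than loss of water, the outcome should be governed by product stability and not by the kinetic face selectivity of the first bond formation. C5 should settle as the trans-fused 5α-H epimer because either cis-decalin chair pair pushes the fully substituted C4 or the C6 acyl carbon into an axial position; C4 should place the small hydroxyl axial (β, beside axial C14 and within hydrogen-bond reach of O6) and C15 equatorial because the opposite epimer suffers a methyl–methyl 1,3-diaxial contact; C7 relaxes to the equatorial 7β-isopropyl epimer, so any 7-epimer present in 6 converges. The step needs site selectivity among four enolisable positions: enolates at C7 and C15 could only close eight-membered rings, and attack of the C3 enolate on the crowded C6 carbonyl would build a bridged bicyclo[3.3.1]nonane, a reversible dead end because its bridgehead position forbids dehydration. Dehydration of 7 is held back by the mild, water-containing medium and by the allylic strain between C15 and O6 in the twisted conjugated enone that would result.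

Step 4
Reactants: 7 4β-hydroxy-5αH-eudesman-6-one
Product: 9 eudesmane-4β,6β-diol, via 4-O-diethylboryl chelate 8 (not isolated)
Conditions: Et2BOMe (1.2 equiv), THF/MeOH (4:1), −78 °C; NaBH4, −78 → −20 °C; AcOH, then repeated evaporation from MeOH
Reagents that add atoms: none
Why: In this Narasaka–Prasad reduction boron ties the axial 4β-oxygen to the C6 carbonyl oxygen on the β face, which axial C14 already screens, so external hydride can only arrive from the α face and should give the axial 6β-alcohol (6R), while the low temperature and the absence of free base exclude retro-aldol cleavage.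

Step 5
Reactants: 10 (E)-3-hydroxycinnamic acid
Product: 12 (E)-3-[3-(tert-butyldimethylsilyloxy)phenyl]prop-2-enoic acid, via bis-silylated silyl ester 11 (not isolated)
Conditions: TBSCl (2.3 equiv), imidazole, DMF, rt; crude 11 in AcOH/THF/H2O (3:1:1), rt
Reagents that add atoms: tert-butyldimethylsilyl chloride (TBSCl), CC(C)(C)[Si](C)(C)Cl
Why: Imidazole-promoted silylation of phenol and acid followed by selective hydrolysis of the far more labile silyl ester should leave the acid-tolerant aryl silyl ether, with the E alkene untouched and no stereocentre involved.

Step 6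
Reactants: 9 eudesmane-4β,6β-diol; 12 (E)-3-[3-(tert-butyldimethylsilyloxy)phenyl]prop-2-enoic acid
Product: 14 4β-hydroxyeudesman-6β-yl (E)-3-[3-(tert-butyldimethylsilyloxy)phenyl]prop-2-enoate, via silyl-protected cinnamoyl chloride 13 (not isolated)
Conditions: 12, (COCl)2, DMF (cat.), CH2Cl2, 0 °C → rt, evaporate; then 9, DMAP, Et3N, toluene, rt → 60 °C
Reagents that add atoms: none
Why: In this DMAP-catalysed acylation by an acid chloride only the secondary 6β-hydroxyl should reach the acylpyridinium ion, the tertiary 4β-hydroxyl staying inert, and C6 keeps its configuration because the C–O bond is not broken.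

Step 7
Reactants: 14 4β-hydroxyeudesman-6β-yl (E)-3-[3-(tert-butyldimethylsilyloxy)phenyl]prop-2-enoate
Product: 15 target, (1R,2S,4aR,8S,8aS)-8-hydroxy-4a,8-dimethyl-2-(propan-2-yl)decahydronaphthalen-1-yl (E)-3-(3-hydroxyphenyl)prop-2-enoate
Conditions: HF·pyridine, pyridine, THF, 0 °C → rt
Reagents that add atoms: none
Why: Fluoride-driven cleavage of the aryl silyl ether under buffered, weakly acidic conditions should spare the cinnamate, the tertiary alcohol and all stereocentres.

**Compound list**

1 | (S)-piperitone, (6S)-3-methyl-6-(propan-2-yl)cyclohex-2-en-1-one | CC(C)[C@@H]1CCC(C)=CC1=O | starting material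
2 | 5-bromopent-1-ene | C=CCCCBr | starting material
3 | pent-4-enylmagnesium bromide | C=CCCC[Mg]Br | intermediate
4 | bromomagnesium C5=C6 enolate formed by the conjugate addition | CC(C)[C@@H]1CC[C@@](C)(CCCC=C)C=C1O[Mg]Br | intermediate
5 | (2S,5R)-5-methyl-5-(pent-4-en-1-yl)-2-(propan-2-yl)cyclohexan-1-one | CC(C)[C@@H]1CC[C@@](C)(CCCC=C)CC1=O | intermediate
6 | (2S,5R)-5-methyl-5-(4-oxopentyl)-2-(propan-2-yl)cyclohexan-1-one (1,7-diketone, key-step precursor) | CC(C)[C@@H]1CC[C@@](C)(CCCC(C)=O)CC1=O | intermediate
7 | 4β-hydroxy-5αH-eudesman-6-one, (4S,5R,7S,10R) (key-step product) | CC(C)[C@@H]1CC[C@@]2(C)CCC[C@](C)(O)[C@@H]2C1=O | intermediate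
8 | 4-O-diethylboryl derivative of 7, boron chelated to O6 | CC(C)[C@@H]1CC[C@@]2(C)CCC[C@](C)(OB(CC)CC)[C@@H]2C1=O | intermediate
9 | eudesmane-4β,6β-diol, (4S,5S,6R,7S,10R) | CC(C)[C@@H]1CC[C@@]2(C)CCC[C@](C)(O)[C@@H]2[C@@H]1O | intermediate
10 | (E)-3-hydroxycinnamic acid | OC(=O)/C=C/c1cccc(O)c1 | starting material
11 | tert-butyldimethylsilyl (E)-3-[3-(tert-butyldimethylsilyloxy)phenyl]prop-2-enoate | CC(C)(C)[Si](C)(C)OC(=O)/C=C/c1cccc(O[Si](C)(C)C(C)(C)C)c1 | intermediate
12 | (E)-3-[3-(tert-butyldimethylsilyloxy)phenyl]prop-2-enoic acid | OC(=O)/C=C/c1cccc(O[Si](C)(C)C(C)(C)C)c1 | intermediate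
13 | (E)-3-[3-(tert-butyldimethylsilyloxy)phenyl]prop-2-enoyl chloride | ClC(=O)/C=C/c1cccc(O[Si](C)(C)C(C)(C)C)c1 | intermediate
14 | 4β-hydroxyeudesman-6β-yl (E)-3-[3-(tert-butyldimethylsilyloxy)phenyl]prop-2-enoate | CC(C)[C@@H]1CC[C@@]2(C)CCC[C@](C)(O)[C@@H]2[C@@H]1OC(=O)/C=C/c1cccc(O[Si](C)(C)C(C)(C)C)c1 | intermediate
15 | 4β-hydroxyeudesman-6β-yl (E)-3-(3-hydroxyphenyl)prop-2-enoate, CNP0283603.1 | CC(C)[C@@H]1CC[C@@]2(C)CCC[C@](C)(O)[C@@H]2[C@@H]1OC(=O)/C=C/c1cccc(O)c1 | target

Total step count: 7
Longest linear sequence: 6 steps (1, 2, 3, 4, 6, 7)

**Steps most likely to fail**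

**Step 3 (key step).**
- What may go wrong: the aldol equilibrium may favour the open form or the bridged mode of closure. Slow loss of water may drain the product. C4 and C5 may also settle as a mixture instead of a single arrangement.

**Step 1.**
- What may go wrong: face selection by the catalyst may be eroded by the substituent at C7. The addition may also be sluggish, so that enolisation or 1,2-addition competes.
- Fallback, from 3 back to 5: the quaternary carbon is made first on the unsubstituted enone for which the catalyst system is calibrated, and the isopropyl group is added afterwards.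
- Compound 3 is added under the same copper–NHC conditions to commercial 3-methylcyclohex-2-en-1-one. This should give (R)-3-methyl-3-(pent-4-en-1-yl)cyclohexan-1-one F1.
- Kinetic deprotonation with LDA (THF, −78 °C) at the CH2 remote from the quaternary carbon is followed by transmetalation with ZnCl2 and addition of acetone. This gives (5R)-2-(2-hydroxypropan-2-yl)-5-methyl-5-(pent-4-en-1-yl)cyclohexan-1-one F2.
- Catalytic p-TsOH in warm benzene removes water and gives (R)-5-methyl-5-(pent-4-en-1-yl)-2-(propan-2-ylidene)cyclohexan-1-one F3.
- Li in liquid NH3 reduces only the conjugated double bond and returns 5 as a mixture of C7 epimers, which step 3 levels.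

**Step 6.**
- What may go wrong: acyl transfer to the crowded axial hydroxyl may be too slow, because the hydroxyl is flanked by the isopropyl group and lies syn to C14 and O4. Forcing conditions may then start elimination of the tertiary alcohol.
- Fallback, from 9 back to 15: the ester C–O bond is made with a small, very reactive acyl donor, and the styrene part is built afterwards. Steps 5 and 7 then fall away.
- Compound 9 is esterified with diethylphosphonoacetic acid (DCC, DMAP, CH2Cl2) to give 4β-hydroxyeudesman-6β-yl 2-(diethoxyphosphoryl)acetate F4.
- A Horner–Wadsworth–Emmons olefination under Masamune–Roush conditions follows (LiCl, DBU in excess to cover the phenol, MeCN, rt) with commercial 3-hydroxybenzaldehyde. It should give the E-cinnamate 15 directly.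

Further compounds
F1 | step 1 | (R)-3-methyl-3-(pent-4-en-1-yl)cyclohexan-1-one | O=C1CCC[C@@](C)(CCCC=C)C1
F2 | step 1 | (5R)-2-(2-hydroxypropan-2-yl)-5-methyl-5-(pent-4-en-1-yl)cyclohexan-1-one | CC(C)(O)C1CC[C@@](C)(CCCC=C)CC1=O
F3 | step 1 | (R)-5-methyl-5-(pent-4-en-1-yl)-2-(propan-2-ylidene)cyclohexan-1-one | CC(C)=C1CC[C@@](C)(CCCC=C)CC1=O
F4 | step 6 | 4β-hydroxyeudesman-6β-yl 2-(diethoxyphosphoryl)acetate | CC(C)[C@@H]1CC[C@@]2(C)CCC[C@](C)(O)[C@@H]2[C@@H]1OC(=O)CP(=O)(OCC)OCC
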